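**Plan**

Numbering: C1 allyl bridgehead, C2 CH2, C3 CHOMe, C4 C=O, C5 MeO bridgehead, C6 CHAr, C7 CHMe, C8 CHOH. The enabling feature is that the propano bridge C2–C3–C4 joins C1 and C5. These are the two α-carbons of the five-membered ring C1–C8–C5–C6–C7 once C8 is a ketone, and the bridge has the carbon and oxygen pattern of 2-methoxyacrolein.
Retrosynthetic cuts, in order: redox exchange between C4 and C8 together with inversion at C3; C4–C5 (aldol) and C1–C2 (Michael) in one operation; C7–CH3 (cuprate); C1–allyl (Stille); C5–O (Rubottom); C6–aryl (copper-catalysed Grignard addition).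
Forward: the five-membered ring is bought and substituted position by position up to a regiodefined C1–C8 enol silane. The six-membered ring C1–C2–C3–C4–C5–C8 is then closed on it, and only redox and stereochemical adjustment follow.
Stereochemistry: the single centre of (S)-4-silyloxycyclopentenone places the aryl group at C6 and is then eliminated. C6 directs C5–O and C7–CH3, C7 directs C1, the tether fixes C5, the endo aryl group fixes C4, the C4 aluminium alkoxide steers hydride to C8, and C3 is set last by exo-face protonation of the C3–C4 enolate.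

Key step: step 10

Conventions: Ar = 4-methoxy-3-(triisopropylsilyloxy)phenyl. In the bicycle, exo means turned towards the one-carbon bridge C8 and endo means turned away from it. The target carries Ar endo, CH3 exo, C3–OMe endo, and C8–OH over the propano bridge.
Assumption: the ring closure of the key step is taken to be reversible under its acidic conditions. The bicyclic intermediates before the inversion step are therefore drawn as the thermodynamic C3 epimer (methoxy exo). The other epimer would pass through the same enolate and converge.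

**Step 1**
Reactants: 1 5-bromo-2-methoxyphenol
Product: 2 (5-bromo-2-methoxyphenoxy)triisopropylsilane
Conditions: iPr3SiCl (1.1 equiv), imidazole (2 equiv), DMF, 23 °C
Reagents that add atoms: triisopropylsilyl chloride, CC(C)[Si](Cl)(C(C)C)C(C)C
Why: Imidazole-promoted silylation of a phenol is routine, and the triisopropylsilyl ether is chosen because it survives Grignard formation, MeLi, amidine base and aqueous acid and still leaves with buffered fluoride at the end.

**Step 2**
Reactants: 2 (5-bromo-2-methoxyphenoxy)triisopropylsilane; 3 (S)-4-(tert-butyldimethylsilyloxy)cyclopent-2-en-1-one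
Product: 5 (3R,4S)-3-Ar-4-(tert-butyldimethylsilyloxy)-1-(trimethylsilyloxy)cyclopent-1-ene, via arylmagnesium bromide 4 (not isolated)
Conditions: 2, Mg, THF, reflux; then CuI (10 mol %), LiCl (20 mol %), Me3SiCl (2 equiv), 3, THF, −78 → −40 °C
Reagents that add atoms: chlorotrimethylsilane, C[Si](C)(C)Cl
Why: Copper-catalysed, Me3SiCl-accelerated conjugate addition of a Grignard reagent: the aryl group enters C6 anti to the neighbouring silyloxy group, so the purchased centre sets C6, and immediate O-silylation stores the enolate as its regiodefined enol silane before the β-silyloxy group can be eliminated.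

**Step 3**
Reactants: 5 (3R,4S)-3-Ar-4-(tert-butyldimethylsilyloxy)-1-(trimethylsilyloxy)cyclopent-1-ene
Product: 7 (2S,3S,4S)-3-Ar-4-(tert-butyldimethylsilyloxy)-2-hydroxycyclopentan-1-one, via α-trimethylsilyloxy ketone 6 (not isolated)
Conditions: mCPBA (1.1 equiv), hexane–CH2Cl2, −15 °C; then citric acid (10 mol %), MeOH, 0 °C
Reagents that add atoms: 3-chloroperoxybenzoic acid, OOC(=O)c1cccc(Cl)c1
Why: Rubottom oxidation: the electron-rich enol silane is epoxidised on the face anti to the adjacent aryl group, silyl migration gives 6, and acid-catalysed methanolysis removes only the trimethylsilyl group, leaving the hydroxyl at C5 trans to the aryl group.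

**Step 4**
Reactants: 7 (2S,3S,4S)-3-Ar-4-(tert-butyldimethylsilyloxy)-2-hydroxycyclopentan-1-one
Product: 8 (2S,3S,4S)-3-Ar-4-(tert-butyldimethylsilyloxy)-2-methoxycyclopentan-1-one
Conditions: MeI (10 equiv), Ag2O (2 equiv), 4 Å molecular sieves, CH2Cl2, 23 °C, dark
Reagents that add atoms: iodomethane, CI
Why: Purdie methylation (MeI, Ag2O) etherifies the α-ketol without a soluble base, so neither epimerisation at C5, ketol rearrangement nor premature loss of the β-silyloxy group is expected, and no stereocentre is touched.

**Step 5**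
Reactants: 8 (2S,3S,4S)-3-Ar-4-(tert-butyldimethylsilyloxy)-2-methoxycyclopentan-1-one
Product: 9 (4S,5S)-4-Ar-5-methoxycyclopent-2-en-1-one
Conditions: DBU (1.1 equiv), CH2Cl2, −20 → 0 °C, short contact, pH 7 buffer quench
Reagents that add atoms: none
Why: E1cB elimination of a β-silyloxy ketone with an amidine base is the standard passage from 3-substituted 4-silyloxycyclopentanones to 4-substituted cyclopentenones; it removes the relay centre after use, and low temperature with short contact is meant to spare the benzylic γ-hydrogen at C6.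

**Step 6**
Reactants: 9 (4S,5S)-4-Ar-5-methoxycyclopent-2-en-1-one
Product: 10 (4S,5S)-4-Ar-2-iodo-5-methoxycyclopent-2-en-1-one
Conditions: I2 (1.5 equiv), pyridine–CH2Cl2, 0 → 23 °C
Reagents that add atoms: iodine, II
Why: α-Iodination of an enone with I2 and pyridine proceeds by conjugate addition of pyridine, iodination of the resulting enolate and loss of pyridine, conditions too weakly basic to disturb C5 or C6.

**Step 7**
Reactants: 10 (4S,5S)-4-Ar-2-iodo-5-methoxycyclopent-2-en-1-one; 11 allyltributylstannane
Product: 12 (4S,5S)-2-allyl-4-Ar-5-methoxycyclopent-2-en-1-one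
Conditions: 11 (1.3 equiv), Pd2(dba)3 (2.5 mol %), AsPh3 (20 mol %), CuI (10 mol %), NMP, 23 → 40 °C
Reagents that add atoms: none
Why: Stille coupling of a 2-iodoenone with an allylstannane under zerovalent palladium with the fast AsPh3/CuI ligand system runs near room temperature, which should keep the skipped diene from moving into conjugation and leave C5 and C6 untouched.

**Step 8**
Reactants: 12 (4S,5S)-2-allyl-4-Ar-5-methoxycyclopent-2-en-1-one
Product: 13 (3R,4S,5S)-2-allyl-4-Ar-5-methoxy-3-methyl-1-(trimethylsilyloxy)cyclopent-1-ene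
Conditions: Me2CuLi (1.5 equiv, from MeLi and CuI), Me3SiCl (3 equiv), Et2O–THF, −78 °C; cold non-acidic work-up
Reagents that add atoms: methyllithium, [Li]C; chlorotrimethylsilane, C[Si](C)(C)Cl
Why: Me3SiCl-accelerated Gilman cuprate addition: methyl enters C7 anti to the adjacent C6 aryl group, and O-silylation of the enolate where it is born gives the tetrasubstituted C1–C8 enol silane free of any C5–C8 isomer.

**Step 9**
Reactants: 14 1,1,2-trimethoxyethane
Product: 16 2-methoxyacrolein, via methoxyacetaldehyde 15 (not isolated)
Conditions: Amberlyst 15 (H+ form), H2O, 60 °C; filter; then 37% aq. CH2O, pyrrolidine (10 mol %), EtCO2H (10 mol %), iPrOH, 45 °C; distil, use fresh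
Reagents that add atoms: water, O; formaldehyde, C=O
Why: Acid-catalysed acetal hydrolysis followed by amine-catalysed Mannich-type α-methylenation of the aldehyde with aqueous formaldehyde is the general route to 2-substituted acroleins, and no stereocentre is involved.

**Step 10**
Reactants: 13 (3R,4S,5S)-2-allyl-4-Ar-5-methoxy-3-methyl-1-(trimethylsilyloxy)cyclopent-1-ene; 16 2-methoxyacrolein
Product: 19 (1S,3R,4R,5R,6S,7R)-1-allyl-6-Ar-4-hydroxy-3,5-dimethoxy-7-methylbicyclo[3.2.1]octan-8-one, via lithium enolate 17 (not isolated), via keto aldehyde 18 (not isolated)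
Conditions: 13, MeLi (1.0 equiv), THF, 0 °C; cannulated at −78 °C into 16 (1.2 equiv) precomplexed with Al(OC6H3-2,6-Ph2)3 (1.3 equiv, from AlMe3 and 2,6-diphenylphenol), toluene; then 2 M aq. HCl, THF, −78 → 23 °C
Reagents that add atoms: none
Why: MeLi cleaves the O–Si bond of 13 to give the regiodefined C1–C8 lithium enolate 17, which adds to the CH2 terminus of 16 while the formyl group is buried in the cavity of Al(OC6H3-2,6-Ph2)3 (bond C1–C2); the acid quench releases keto aldehyde 18, whose ketone enolises towards C5 and attacks the protonated formyl carbon (bond C4–C5). The closest known reaction types are the conjugate addition of lithium enolates to enals complexed by this bulky aluminium phenoxide and the Michael–aldol α,α′-annulation of cyclopentanones with enals, which gives 4-hydroxybicyclo[3.2.1]octan-8-ones. The only ring formed, the six-membered ring C1–C2–C3–C4–C5–C8, closes in the 6-(enolendo)-exo-trig mode. C1 is controlled by the adjacent C7 methyl group (attack anti to it, so that allyl ends cis to methyl), C5 by the three-atom tether, which can reach C5 only on the face it occupies at C1 although that is the aryl-bearing face, C4 by the endo aryl group, which leaves room for the hydroxyl only in the exo (axial) position where it can also hydrogen-bond to O8, and C3, which epimerises freely in 18, by the reversibility of the closure, which should select the flattened chair with an exo (equatorial) methoxy group; this last centre is opposite to the target and is inverted in step 13. The step needs C1 before C5 as nucleophilic site, 1,4- before 1,2-addition and a single mode of closure: the first is secured by the enol silane born from a cuprate addition, the second by a tetrasubstituted donor meeting an unsubstituted CH2 terminus while the carbonyl carbon is shielded, the third by the quaternary C1, which leaves C5–H as the only enolisable position of the ketone, and by the fact that the aldehyde enol could only close a four-membered ring. The Lewis acid is bound to the acceptor before the donor arrives because 13, an α′-methoxy enol silane, could itself be ionised to an oxyallyl cation by a free Lewis acid.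

**Step 11**
Reactants: 19 (1S,3R,4R,5R,6S,7R)-1-allyl-6-Ar-4-hydroxy-3,5-dimethoxy-7-methylbicyclo[3.2.1]octan-8-one
Product: 20 (1S,3R,4R,5S,6S,7R,8S)-1-allyl-6-Ar-3,5-dimethoxy-7-methylbicyclo[3.2.1]octane-4,8-diol
Conditions: iBu2AlH (3.5 equiv), CH2Cl2, −78 → −20 °C; aqueous work-up
Reagents that add atoms: none
Why: 1,3-syn-selective iBu2AlH reduction of a β-hydroxy ketone: the first equivalent turns the axial C4 hydroxyl into a bulky aluminium alkoxide that carries no hydride and sits over the propano-bridge face of C8, held there by the neighbouring methoxy oxygens and O8, so a further equivalent can deliver hydride only from the ethano-bridge face past the exo hydrogen of C6, which turns the new hydroxyl towards the propano bridge (8S, cis-diaxial to the C4 hydroxyl).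

**Step 12**
Reactants: 20 (1S,3R,4R,5S,6S,7R,8S)-1-allyl-6-Ar-3,5-dimethoxy-7-methylbicyclo[3.2.1]octane-4,8-diol
Product: 21 (1S,3R,5S,6S,7R,8S)-1-allyl-6-Ar-8-hydroxy-3,5-dimethoxy-7-methylbicyclo[3.2.1]octan-4-one
Conditions: Dess–Martin periodinane (1.05 equiv), CH2Cl2, 0 °C
Reagents that add atoms: none
Why: Dess–Martin oxidation with one equivalent of oxidant should pick C4, because the C8 carbinol lies between two fully substituted carbons and would have to become trigonal in the strained one-carbon bridge, whereas oxidation at C4 gives an unstrained cyclohexanone and relieves the 1,3-diaxial oxygen–oxygen contact, and the neutral medium avoids retro-aldol cleavage.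

**Step 13**
Reactants: 21 (1S,3R,5S,6S,7R,8S)-1-allyl-6-Ar-8-hydroxy-3,5-dimethoxy-7-methylbicyclo[3.2.1]octan-4-one
Product: 23 (1S,3S,5S,6S,7R,8S)-1-allyl-6-Ar-8-hydroxy-3,5-dimethoxy-7-methylbicyclo[3.2.1]octan-4-one, via dilithium enolate alkoxide 22 (not isolated)
Conditions: LiN(iPr)2 (3 equiv), THF, −78 → −30 °C; then AcOH (8 equiv) in THF, −78 °C
Reagents that add atoms: none
Why: Enolisation followed by kinetic protonation: only C3–H is acidic since C5 is quaternary, the dianion 22 is protected against retro-aldol cleavage, and the proton then enters C3 on the exo face, because the endo face is walled off by the C6 aryl group and the ethano bridge while the C8 oxygen lying over the exo face can relay the proton, so hydrogen ends exo and methoxy endo (3S).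

**Step 14**
Reactants: 23 (1S,3S,5S,6S,7R,8S)-1-allyl-6-Ar-8-hydroxy-3,5-dimethoxy-7-methylbicyclo[3.2.1]octan-4-one
Product: 24 (1S,3S,5S,6S,7R,8S)-1-allyl-8-hydroxy-6-(3-hydroxy-4-methoxyphenyl)-3,5-dimethoxy-7-methylbicyclo[3.2.1]octan-4-one (CNP0209708.1)
Conditions: Bu4NF (1.2 equiv), AcOH (1.5 equiv), THF, 0 °C
Reagents that add atoms: none
Why: Fluoride cleavage of a phenolic silyl ether is fast at 0 °C, and acetic acid buffers fluoride and the liberated phenoxide so that neither the freshly set C3 centre nor the β-hydroxy ketone (retro-aldol) is put at risk.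

**Compound list**

1 | 5-bromo-2-methoxyphenol | COc1ccc(Br)cc1O | starting material
2 | (5-bromo-2-methoxyphenoxy)triisopropylsilane | COc1ccc(Br)cc1O[Si](C(C)C)(C(C)C)C(C)C | intermediate
3 | (S)-4-(tert-butyldimethylsilyloxy)cyclopent-2-en-1-one | O=C1C=C[C@@H](O[Si](C)(C)C(C)(C)C)C1 | starting material
4 | [4-methoxy-3-(triisopropylsilyloxy)phenyl]magnesium bromide | COc1ccc([Mg]Br)cc1O[Si](C(C)C)(C(C)C)C(C)C | intermediate
5 | (3R,4S)-3-Ar-4-(tert-butyldimethylsilyloxy)-1-(trimethylsilyloxy)cyclopent-1-ene (Ar trans to OTBS) | C[Si](C)(C)OC1=C[C@H](c2ccc(OC)c(O[Si](C(C)C)(C(C)C)C(C)C)c2)[C@@H](O[Si](C)(C)C(C)(C)C)C1 | intermediate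
6 | (2S,3R,4S)-3-Ar-4-(tert-butyldimethylsilyloxy)-2-(trimethylsilyloxy)cyclopentan-1-one | O=C1C[C@H](O[Si](C)(C)C(C)(C)C)[C@@H](c2ccc(OC)c(O[Si](C(C)C)(C(C)C)C(C)C)c2)[C@@H]1O[Si](C)(C)C | intermediate
7 | (2S,3S,4S)-3-Ar-4-(tert-butyldimethylsilyloxy)-2-hydroxycyclopentan-1-one (OH trans to Ar, Ar trans to OTBS) | O=C1C[C@H](O[Si](C)(C)C(C)(C)C)[C@@H](c2ccc(OC)c(O[Si](C(C)C)(C(C)C)C(C)C)c2)[C@@H]1O | intermediate
8 | (2S,3S,4S)-3-Ar-4-(tert-butyldimethylsilyloxy)-2-methoxycyclopentan-1-one | O=C1C[C@H](O[Si](C)(C)C(C)(C)C)[C@@H](c2ccc(OC)c(O[Si](C(C)C)(C(C)C)C(C)C)c2)[C@@H]1OC | intermediate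
9 | (4S,5S)-4-Ar-5-methoxycyclopent-2-en-1-one (trans) | O=C1C=C[C@@H](c2ccc(OC)c(O[Si](C(C)C)(C(C)C)C(C)C)c2)[C@@H]1OC | intermediate
10 | (4S,5S)-4-Ar-2-iodo-5-methoxycyclopent-2-en-1-one | O=C1C(I)=C[C@@H](c2ccc(OC)c(O[Si](C(C)C)(C(C)C)C(C)C)c2)[C@@H]1OC | intermediate
11 | allyltributylstannane | C=CC[Sn](CCCC)(CCCC)CCCC | starting material
12 | (4S,5S)-2-allyl-4-Ar-5-methoxycyclopent-2-en-1-one | C=CCC1=C[C@@H](c2ccc(OC)c(O[Si](C(C)C)(C(C)C)C(C)C)c2)[C@H](OC)C1=O | intermediate
13 | (3R,4S,5S)-2-allyl-4-Ar-5-methoxy-3-methyl-1-(trimethylsilyloxy)cyclopent-1-ene (C1–C8 enol silane; CH3 trans to Ar, OMe trans to Ar) | C=CCC1=C(O[Si](C)(C)C)[C@@H](OC)[C@H](c2ccc(OC)c(O[Si](C(C)C)(C(C)C)C(C)C)c2)[C@H]1C | intermediate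
14 | 1,1,2-trimethoxyethane | COCC(OC)OC | starting material
15 | methoxyacetaldehyde | COCC=O | intermediate
16 | 2-methoxyacrolein | C=C(OC)C=O | intermediate
17 | lithium enolate of (2-allyl-4-Ar-5-methoxy-3-methyl)cyclopentanone, C1–C8 regioisomer | C=CCC1=C(O[Li])[C@@H](OC)[C@H](c2ccc(OC)c(O[Si](C(C)C)(C(C)C)C(C)C)c2)[C@H]1C | intermediate
18 | 3-[(1S,2R,3S,4S)-1-allyl-3-Ar-4-methoxy-2-methyl-5-oxocyclopentyl]-2-methoxypropanal (interconverting epimers at the CHOMe carbon) | C=CC[C@@]1(CC(OC)C=O)C(=O)[C@@H](OC)[C@H](c2ccc(OC)c(O[Si](C(C)C)(C(C)C)C(C)C)c2)[C@H]1C | intermediate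
19 | (1S,3R,4R,5R,6S,7R)-1-allyl-6-Ar-4-hydroxy-3,5-dimethoxy-7-methylbicyclo[3.2.1]octan-8-one (Ar endo, CH3 exo, 3-OMe exo, 4-OH exo) | C=CC[C@]12C[C@@H](OC)[C@@H](O)[C@](OC)([C@H](c3ccc(OC)c(O[Si](C(C)C)(C(C)C)C(C)C)c3)[C@H]1C)C2=O | intermediate
20 | (1S,3R,4R,5S,6S,7R,8S)-1-allyl-6-Ar-3,5-dimethoxy-7-methylbicyclo[3.2.1]octane-4,8-diol (8-OH over the propano bridge) | C=CC[C@]12C[C@@H](OC)[C@@H](O)[C@](OC)([C@H](c3ccc(OC)c(O[Si](C(C)C)(C(C)C)C(C)C)c3)[C@H]1C)[C@H]2O | intermediate
21 | (1S,3R,5S,6S,7R,8S)-1-allyl-6-Ar-8-hydroxy-3,5-dimethoxy-7-methylbicyclo[3.2.1]octan-4-one (3-OMe exo) | C=CC[C@]12C[C@@H](OC)C(=O)[C@](OC)([C@H](c3ccc(OC)c(O[Si](C(C)C)(C(C)C)C(C)C)c3)[C@H]1C)[C@H]2O | intermediate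
22 | dilithium C3–C4 enolate C8 alkoxide of 21 | C=CC[C@]12CC(OC)=C(O[Li])[C@](OC)([C@H](c3ccc(OC)c(O[Si](C(C)C)(C(C)C)C(C)C)c3)[C@H]1C)[C@H]2O[Li] | intermediate
23 | (1S,3S,5S,6S,7R,8S)-1-allyl-6-Ar-8-hydroxy-3,5-dimethoxy-7-methylbicyclo[3.2.1]octan-4-one (3-OMe endo) | C=CC[C@]12C[C@H](OC)C(=O)[C@](OC)([C@H](c3ccc(OC)c(O[Si](C(C)C)(C(C)C)C(C)C)c3)[C@H]1C)[C@H]2O | intermediate
24 | (1S,3S,5S,6S,7R,8S)-1-allyl-8-hydroxy-6-(3-hydroxy-4-methoxyphenyl)-3,5-dimethoxy-7-methylbicyclo[3.2.1]octan-4-one | C=CC[C@]12C[C@H](OC)C(=O)[C@](OC)([C@H](c3ccc(OC)c(O)c3)[C@H]1C)[C@H]2O | target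

**Step count and risks**

Total step count: 14. Longest linear sequence: 13 steps (1 to 24 through steps 1–8 and 10–14). Step 9 is a one-step side branch.

Steps most likely to fail:

Step 10. The hindered enolate may attack the formyl carbon, or it may polymerise the acceptor, instead of adding to its CH2 terminus. The closure may also stall, because the aldol equilibrium has to pay for the aryl group on the closing face. The fallback sets out from 13 and 16 and comes back at 19, and it replaces the conjugate addition by an alkylation. Compound 16 is first treated with Me2S and tBuMe2SiOTf (CH2Cl2, −78 °C) to give (Z)-[3-(tert-butyldimethylsilyloxy)-2-methoxyprop-2-enyl]dimethylsulfonium trifluoromethanesulfonate F1. In this salt the formyl carbon is masked as an enol silane and the C2 methylene is the only electrophilic carbon. Enolate 17, made from 13 with MeLi as before, displaces dimethyl sulfide to give (2S,3S,4R,5S)-5-allyl-3-Ar-5-[(Z)-3-(tert-butyldimethylsilyloxy)-2-methoxyprop-2-enyl]-2-methoxy-4-methylcyclopentan-1-one F2, which is isolated. Treatment with 2 M HCl in THF then frees 18 and closes it to 19.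

Step 11. Facial selectivity may be poor, since the exo methyl group at C7 hinders the face from which hydride has to come, and the ketone between two quaternary carbons may react sluggishly. The fallback sets out from 19 and comes back at 20. Hydride transfer under steric approach control is given up for single-electron reduction with SmI2 and water in THF at 0 °C.
- The ketyl is pyramidal. Bound to trivalent samarium that is chelated by the axial C4 hydroxyl, it holds O8 on the propano side, so protonation should come from the ethano side.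
- The C5–OMe bond lies in the nodal plane of the ketyl and at a bridgehead, so reductive loss of methoxide is not expected.
- The allyl group could only close a four-membered or a 5-endo ring.
- No compound outside the list is made (F0).

Step 13. Removal of the endo hydrogen at C3 may be slow, which would give the lithium alkoxide time for retro-aldol cleavage, and the exo-face preference in the protonation may be insufficient. The fallback sets out from 21 and comes back at 23, and it replaces kinetic control by equilibration with recycling. Catalytic DBU in toluene at 23 °C interconverts 21 and 23 through the enol, with the C8 hydroxyl shuttling protons on the exo face. The dipole of the α-methoxy ketone favours the quasi-axial endo methoxy group, so a usable share of 23 is expected. The epimers are separated by chromatography and recovered 21 is resubmitted. No compound outside the list is made (F0).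

**Further compounds**

F1 | step 10 | (Z)-[3-(tert-butyldimethylsilyloxy)-2-methoxyprop-2-enyl]dimethylsulfonium trifluoromethanesulfonate | C[S+](C)C/C(OC)=C/O[Si](C)(C)C(C)(C)C.[O-]S(=O)(=O)C(F)(F)F
F2 | step 10 | (2S,3S,4R,5S)-5-allyl-3-Ar-5-[(Z)-3-(tert-butyldimethylsilyloxy)-2-methoxyprop-2-enyl]-2-methoxy-4-methylcyclopentan-1-one | C=CC[C@@]1(C/C(OC)=C/O[Si](C)(C)C(C)(C)C)C(=O)[C@@H](OC)[C@H](c2ccc(OC)c(O[Si](C(C)C)(C(C)C)C(C)C)c2)[C@H]1C
F0 | step 11 | none | none
F0 | step 13 | none | none
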